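## Retrosynthetic overview

1. Numbering follows chroman-2-one: O1, C2(=O), C3, C4 (stereocentre), C4a, C5, C6 (phenethyl), C7 (OH), C8, C8a. Ring B is C4a–C8a.
2. Enabling feature: the C7–OH lies para to C4a and meta to C8a. Oxidising this phenol turns ring B into the cross-conjugated dienone C7(=O)/C8=C8a/C5=C6. C8a is then an enone β-carbon six atoms from the carboxyl oxygen, and the C6 phenethyl group disarms the rival β-carbon C5.
3. O1–C8a is cut last. An open (S)-3,3-diarylpropanoate monophenol is dearomatised, lactonised by a 6-exo oxa-Michael closure and rearomatised by loss of MeOH. The δ-lactone is the only ring the route forms; all three benzene rings are bought.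
4. The C4–aryl bond comes from a rhodium-catalysed asymmetric 1,4-addition to a cinnamate, C6–CH2 from a B-alkyl Suzuki–Miyaura coupling, and C3=C4 from an HWE olefination of 3-bromo-4-hydroxybenzaldehyde.
5. The endgame is hydrogenolysis of the two catechol benzyl ethers.

Key step: step 7

Assumption: 1,2-bis(benzyloxy)-4-bromobenzene (8) is taken as purchasable; it is otherwise one benzylation away from 4-bromocatechol.

## Route

Step 1
Reactants: 1 3-bromo-4-hydroxybenzaldehyde
Product: 2 3-bromo-4-[(triisopropylsilyl)oxy]benzaldehyde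
Conditions: TIPSCl, imidazole, DMF, rt
Reagents that add atoms: triisopropylsilyl chloride, CC(C)[Si](Cl)(C(C)C)C(C)C
Why: Standard phenol silylation; the bulky TIPS ether should survive the basic aqueous media of steps 3 and 5 and can be removed by fluoride beside benzyl ethers and a tert-butyl ester.

Step 2
Reactants: 2 3-bromo-4-[(triisopropylsilyl)oxy]benzaldehyde; 3 tert-butyl diethylphosphonoacetate
Product: 4 tert-butyl (E)-3-{3-bromo-4-[(triisopropylsilyl)oxy]phenyl}acrylate
Conditions: NaH, THF, 0 °C → rt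
Reagents that add atoms: none
Why: Horner–Wadsworth–Emmons olefination of an aryl aldehyde with a stabilised phosphonate should give the E-cinnamate.

Step 3
Reactants: 4 tert-butyl (E)-3-{3-bromo-4-[(triisopropylsilyl)oxy]phenyl}acrylate; 5 3,4-dimethoxystyrene
Product: 7 tert-butyl (E)-3-{3-[2-(3,4-dimethoxyphenyl)ethyl]-4-[(triisopropylsilyl)oxy]phenyl}acrylate, via B-[2-(3,4-dimethoxyphenyl)ethyl]-9-borabicyclo[3.3.1]nonane 6 (not isolated)
Conditions: 5 (slight excess over borane), 9-BBN-H, THF, 0 °C → rt; then 4, PdCl2(dppf) (5 mol %), aq. K3PO4, DMF/THF, 50 °C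
Reagents that add atoms: none
Why: Anti-Markovnikov hydroboration of the styrene followed by B-alkyl Suzuki–Miyaura coupling installs the saturated two-carbon link directly, so no alkene has to be reduced beside the acrylate.

Step 4
Reactants: 8 1,2-bis(benzyloxy)-4-bromobenzene
Product: 10 [3,4-bis(benzyloxy)phenyl]boronic acid, via 3,4-bis(benzyloxy)phenyllithium 9 (not isolated)
Conditions: n-BuLi, THF, −78 °C; B(OiPr)3, −78 °C → rt; aq. HCl
Reagents that add atoms: triisopropyl borate, CC(C)OB(OC(C)C)OC(C)C; water, O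
Why: Bromine–lithium exchange at low temperature outruns any attack on the benzyl ethers, and borate trapping with hydrolysis is the standard route to arylboronic acids.

Step 5
Reactants: 7 tert-butyl (E)-3-{3-[2-(3,4-dimethoxyphenyl)ethyl]-4-[(triisopropylsilyl)oxy]phenyl}acrylate; 10 [3,4-bis(benzyloxy)phenyl]boronic acid
Product: 11 tert-butyl (3S)-3-[3,4-bis(benzyloxy)phenyl]-3-{3-[2-(3,4-dimethoxyphenyl)ethyl]-4-[(triisopropylsilyl)oxy]phenyl}propanoate
Conditions: [RhCl(C2H4)2]2 (1.5 mol %), (S,S)-Ph-bod* (3.3 mol %), aq. KOH (0.5 equiv), 10 (2 equiv), dioxane/H2O, 50 °C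
Reagents that add atoms: none
Why: Hayashi–Miyaura asymmetric 1,4-addition, for which tert-butyl cinnamates and C2-symmetric chiral dienes are a proven pairing; delivery of the aryl group to the C3 Si face gives the (S)-ester (the spatial arrangement of C4 in the target), the quadrant model of this ligand family predicts that face for the (S,S)-ligand, and the antipodal ligand is the remedy if a test run shows the opposite sense.

Step 6
Reactants: 11 tert-butyl (3S)-3-[3,4-bis(benzyloxy)phenyl]-3-{3-[2-(3,4-dimethoxyphenyl)ethyl]-4-[(triisopropylsilyl)oxy]phenyl}propanoate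
Product: 12 tert-butyl (3S)-3-[3,4-bis(benzyloxy)phenyl]-3-{3-[2-(3,4-dimethoxyphenyl)ethyl]-4-hydroxyphenyl}propanoate
Conditions: TBAF, AcOH, THF, 0 °C
Reagents that add atoms: none
Why: Buffered fluoride cleaves only the aryl silyl ether and leaves the ester, the benzyl ethers and the non-acidic C3–H untouched.

Step 7
Reactants: 12 tert-butyl (3S)-3-[3,4-bis(benzyloxy)phenyl]-3-{3-[2-(3,4-dimethoxyphenyl)ethyl]-4-hydroxyphenyl}propanoate
Product: 16 (4R)-4-[3,4-bis(benzyloxy)phenyl]-6-[2-(3,4-dimethoxyphenyl)ethyl]-7-hydroxychroman-2-one, via para-quinol methyl ether 13 (not isolated), via bicyclic silyl dienol ether 14 (not isolated), via aryl trimethylsilyl ether 15 (not isolated)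
Conditions: PhI(OAc)2 (1.1 equiv), MeOH, 0 °C; evaporate, toluene azeotrope; then TMSOTf (3 equiv), 2,6-di-tert-butyl-4-methylpyridine (3.5 equiv), CH2Cl2, −78 → 0 °C; aq. citric acid/THF work-up
Reagents that add atoms: none
Why: Proposed new method: stage 1 is the known hypervalent-iodine oxidative dearomatisation of a 4-alkylphenol, in which PhI(OAc)2 attacks only the free C7–OH and methanol is captured at the para carbon C4a (the carboxyl group stays masked as the tert-butyl ester so that no C4a spirolactone can form), giving both C4a epimers of dienone 13, where C8a is now the β-carbon of the enone C7(=O)–C8=C8a. Stage 2 is the new part: TMSOTf silylates the C7 carbonyl oxygen, the ester carbonyl oxygen adds to C8a (6-exo-trig oxa-Michael closure of the δ-lactone, cis ring fusion for geometric reasons), the tert-butyl cation is shed as isobutene, and the adduct is born directly as silyl dienol ether 14, in effect the methyl ether of an arene hydrate. A second TMSOTf ionises the tertiary allylic C4a–OMe bond of 14 to a cyclohexadienyl cation that carries alkyl groups on two of its three charge-bearing carbons (C4a and C6), and irreversible loss of H-8a to the hindered pyridine rearomatises ring B to 15, whose silyl ether falls off on work-up. The closest known reaction types are acid- or silyl-triflate-promoted intramolecular oxa-Michael additions to para-quinol-derived cyclohexadienones, the conjugate addition/eliminative rearomatisation of para-quinols and their ethers that gives meta-functionalised phenols with C, N and S nucleophiles, and lactonisations in which a tert-butyl ester serves as the oxygen nucleophile, whereas the combination with a carboxyl oxygen appears to have no direct precedent. No lasting stereocentre is made, since C4a and C8a are stereogenic only in 13 and 14 and are flattened again, so both C4a epimers converge on one product, and C4 keeps the configuration set in step 5 because its C–H bond is never broken (the descriptor changes from S to R only through CIP priorities). The step needs C8a over C5, secured by the C6 phenethyl group that makes C5=C6 the α-substituted and more hindered enone arm, and it needs oxygen capture to outrun the 1,2-shift of C4, secured by the six-membered transition state, the low temperature and the buffered, acid-free medium.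

Step 8
Reactants: 16 (4R)-4-[3,4-bis(benzyloxy)phenyl]-6-[2-(3,4-dimethoxyphenyl)ethyl]-7-hydroxychroman-2-one
Product: 17 (4R)-4-(3,4-dihydroxyphenyl)-6-[2-(3,4-dimethoxyphenyl)ethyl]-7-hydroxychroman-2-one (target)
Conditions: H2 (1 atm), 10 % Pd/C, EtOAc/THF, rt
Reagents that add atoms: none
Why: Hydrogenolysis of aryl benzyl ethers in a neutral, non-nucleophilic solvent spares the aryl ester lactone and the methyl ethers, and C4 carries no benzylic heteroatom, so its configuration is not touched.

## Compound list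

1 | 3-bromo-4-hydroxybenzaldehyde | O=Cc1ccc(O)c(Br)c1 | starting material
2 | 3-bromo-4-[(triisopropylsilyl)oxy]benzaldehyde | O=Cc1ccc(O[Si](C(C)C)(C(C)C)C(C)C)c(Br)c1 | intermediate
3 | tert-butyl diethylphosphonoacetate | CCOP(=O)(CC(=O)OC(C)(C)C)OCC | starting material
4 | tert-butyl (E)-3-{3-bromo-4-[(triisopropylsilyl)oxy]phenyl}acrylate | CC(C)(C)OC(=O)/C=C/c1ccc(O[Si](C(C)C)(C(C)C)C(C)C)c(Br)c1 | intermediate
5 | 3,4-dimethoxystyrene | C=Cc1ccc(OC)c(OC)c1 | starting material
6 | B-[2-(3,4-dimethoxyphenyl)ethyl]-9-borabicyclo[3.3.1]nonane | COc1ccc(CCB2C3CCCC2CCC3)cc1OC | intermediate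
7 | tert-butyl (E)-3-{3-[2-(3,4-dimethoxyphenyl)ethyl]-4-[(triisopropylsilyl)oxy]phenyl}acrylate | CC(C)(C)OC(=O)/C=C/c1ccc(O[Si](C(C)C)(C(C)C)C(C)C)c(CCc2ccc(OC)c(OC)c2)c1 | intermediate
8 | 1,2-bis(benzyloxy)-4-bromobenzene | Brc1ccc(OCc2ccccc2)c(OCc2ccccc2)c1 | starting material
9 | 3,4-bis(benzyloxy)phenyllithium | [Li]c1ccc(OCc2ccccc2)c(OCc2ccccc2)c1 | intermediate
10 | [3,4-bis(benzyloxy)phenyl]boronic acid | OB(O)c1ccc(OCc2ccccc2)c(OCc2ccccc2)c1 | intermediate
11 | tert-butyl (3S)-3-[3,4-bis(benzyloxy)phenyl]-3-{3-[2-(3,4-dimethoxyphenyl)ethyl]-4-[(triisopropylsilyl)oxy]phenyl}propanoate | COc1ccc(CCc2cc([C@H](CC(=O)OC(C)(C)C)c3ccc(OCc4ccccc4)c(OCc4ccccc4)c3)ccc2O[Si](C(C)C)(C(C)C)C(C)C)cc1OC | intermediate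
12 | tert-butyl (3S)-3-[3,4-bis(benzyloxy)phenyl]-3-{3-[2-(3,4-dimethoxyphenyl)ethyl]-4-hydroxyphenyl}propanoate | COc1ccc(CCc2cc([C@H](CC(=O)OC(C)(C)C)c3ccc(OCc4ccccc4)c(OCc4ccccc4)c3)ccc2O)cc1OC | intermediate
13 | tert-butyl (3R)-3-[3,4-bis(benzyloxy)phenyl]-3-{3-[2-(3,4-dimethoxyphenyl)ethyl]-1-methoxy-4-oxocyclohexa-2,5-dien-1-yl}propanoate, both epimers at the ring carbon that bears OMe | COc1ccc(CCC2=CC(OC)([C@H](CC(=O)OC(C)(C)C)c3ccc(OCc4ccccc4)c(OCc4ccccc4)c3)C=CC2=O)cc1OC | intermediate
14 | (4R)-4-[3,4-bis(benzyloxy)phenyl]-6-[2-(3,4-dimethoxyphenyl)ethyl]-4a-methoxy-7-[(trimethylsilyl)oxy]-4,4a-dihydro-3H-chromen-2(8aH)-one, cis-fused diastereomers | COc1ccc(CCC2=CC3(OC)C(C=C2O[Si](C)(C)C)OC(=O)C[C@@H]3c2ccc(OCc3ccccc3)c(OCc3ccccc3)c2)cc1OC | intermediate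
15 | (4R)-4-[3,4-bis(benzyloxy)phenyl]-6-[2-(3,4-dimethoxyphenyl)ethyl]-7-[(trimethylsilyl)oxy]chroman-2-one | COc1ccc(CCc2cc3c(cc2O[Si](C)(C)C)OC(=O)C[C@@H]3c2ccc(OCc3ccccc3)c(OCc3ccccc3)c2)cc1OC | intermediate
16 | (4R)-4-[3,4-bis(benzyloxy)phenyl]-6-[2-(3,4-dimethoxyphenyl)ethyl]-7-hydroxychroman-2-one | COc1ccc(CCc2cc3c(cc2O)OC(=O)C[C@@H]3c2ccc(OCc3ccccc3)c(OCc3ccccc3)c2)cc1OC | intermediate
17 | (4R)-4-(3,4-dihydroxyphenyl)-6-[2-(3,4-dimethoxyphenyl)ethyl]-7-hydroxychroman-2-one | COc1ccc(CCc2cc3c(cc2O)OC(=O)C[C@@H]3c2ccc(O)c(O)c2)cc1OC | target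

## Step count and risks

Total step count: 8. Longest linear sequence: 7 (steps 1, 2, 3, 5, 6, 7, 8).

Steps most likely to fail:

**1. Step 7 (proposed new method).** Several processes could outrun the addition/rearomatisation sequence.
- At the oxidation stage, proton loss from C4 would form a quinone methide and erode the configuration.
- After silyl activation of the dienone, the benzylic C4 substituent could undergo a 1,2-shift or heterolytic loss.
- C4a–OMe could ionise before the addition, which would lead to spirolactonisation at C4a.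
- The dimethoxyphenyl ring could capture C5 in a Friedel–Crafts reaction.

The fallback uses known chemistry only and buys the aryl–oxygen bond with a resorcinol. It sets out from 6 and 10 and comes back to the route at 17. Pechmann condensation of 4-bromoresorcinol with malic acid in sulfuric acid gives 6-bromo-7-hydroxycoumarin F1. Benzylation (BnBr, K2CO3, DMF) gives 7-(benzyloxy)-6-bromocoumarin F2. B-alkyl Suzuki–Miyaura coupling with 6 under the conditions of step 3 gives 7-(benzyloxy)-6-[2-(3,4-dimethoxyphenyl)ethyl]coumarin F3. Rhodium/SEGPHOS-catalysed asymmetric 1,4-addition of 10 to the coumarin C3=C4 bond gives (4R)-7-(benzyloxy)-4-[3,4-bis(benzyloxy)phenyl]-6-[2-(3,4-dimethoxyphenyl)ethyl]chroman-2-one F4. Hydrogenolysis as in step 8 then gives 17.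

**2. Step 5.** Carbometalation of the electron-rich, meta-substituted cinnamate may be slow, so that protodeboronation consumes the boronic acid, or the facial discrimination may be insufficient.

The fallback sets out from 7 and 8 and comes back at 11. Mizoroki–Heck arylation of 7 with 8 (Pd(PtBu3)2, Cy2NMe, dioxane, 100 °C) places the new aryl group trans to the ester by syn insertion and syn elimination. This gives tert-butyl (E)-3-[3,4-bis(benzyloxy)phenyl]-3-{3-[2-(3,4-dimethoxyphenyl)ethyl]-4-[(triisopropylsilyl)oxy]phenyl}acrylate F5. Asymmetric conjugate hydrosilylation of this geometrically defined 3,3-diarylacrylate follows, with a rhodium bis(oxazolinyl)phenyl catalyst and (EtO)2MeSiH, then hydrolysis. The hydride sets the stereocentre and leads to 11.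

**3. Step 3.** Protodeboronation or β-hydride elimination of the alkyl partner could compete. Residual B–H could reduce the acrylate, or the silyl ether could be lost in the aqueous base.

The fallback sets out from 4 and 5 and comes back at 11. Mizoroki–Heck coupling of 4 with 5 (Pd(OAc)2, P(o-tol)3, Et3N, DMF, 100 °C) gives tert-butyl (E)-3-{3-[(E)-2-(3,4-dimethoxyphenyl)ethenyl]-4-[(triisopropylsilyl)oxy]phenyl}acrylate F6. The 1,4-addition of 10 under the conditions of step 5 touches only the acrylate. It gives tert-butyl (3S)-3-[3,4-bis(benzyloxy)phenyl]-3-{3-[(E)-2-(3,4-dimethoxyphenyl)ethenyl]-4-[(triisopropylsilyl)oxy]phenyl}propanoate F7. Diimide reduction (TsNHNH2, NaOAc, THF/H2O, reflux) then saturates the stilbene double bond without touching the benzyl ethers and gives 11.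

## Further compounds

F1 | step 7 | 6-bromo-7-hydroxycoumarin | O=c1ccc2cc(Br)c(O)cc2o1
F2 | step 7 | 7-(benzyloxy)-6-bromocoumarin | O=c1ccc2cc(Br)c(OCc3ccccc3)cc2o1
F3 | step 7 | 7-(benzyloxy)-6-[2-(3,4-dimethoxyphenyl)ethyl]coumarin | COc1ccc(CCc2cc3ccc(=O)oc3cc2OCc2ccccc2)cc1OC
F4 | step 7 | (4R)-7-(benzyloxy)-4-[3,4-bis(benzyloxy)phenyl]-6-[2-(3,4-dimethoxyphenyl)ethyl]chroman-2-one | COc1ccc(CCc2cc3c(cc2OCc2ccccc2)OC(=O)C[C@@H]3c2ccc(OCc3ccccc3)c(OCc3ccccc3)c2)cc1OC
F5 | step 5 | tert-butyl (E)-3-[3,4-bis(benzyloxy)phenyl]-3-{3-[2-(3,4-dimethoxyphenyl)ethyl]-4-[(triisopropylsilyl)oxy]phenyl}acrylate | CC(C)(C)OC(=O)/C=C(/c1ccc(OCc2ccccc2)c(OCc2ccccc2)c1)c1ccc(O[Si](C(C)C)(C(C)C)C(C)C)c(CCc2ccc(OC)c(OC)c2)c1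
F6 | step 3 | tert-butyl (E)-3-{3-[(E)-2-(3,4-dimethoxyphenyl)ethenyl]-4-[(triisopropylsilyl)oxy]phenyl}acrylate | CC(C)(C)OC(=O)/C=C/c1ccc(O[Si](C(C)C)(C(C)C)C(C)C)c(/C=C/c2ccc(OC)c(OC)c2)c1
F7 | step 3 | tert-butyl (3S)-3-[3,4-bis(benzyloxy)phenyl]-3-{3-[(E)-2-(3,4-dimethoxyphenyl)ethenyl]-4-[(triisopropylsilyl)oxy]phenyl}propanoate | COc1ccc(/C=C/c2cc([C@H](CC(=O)OC(C)(C)C)c3ccc(OCc4ccccc4)c(OCc4ccccc4)c3)ccc2O[Si](C(C)C)(C(C)C)C(C)C)cc1OC
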